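You cannot run the early readings on as a straight line, for percent of the substrate charged stops at 100, so the line has to bend, and what is asked is how far it has bent at the end of ochre and of grey.

in all of them: free catalyst 36 mM; second catalyst 50 mM
- zeta: substrate 0.32 M; coupling partner 3 M; run made earlier
- delta: substrate 0.54 M; coupling partner 3 M; run made earlier
- epsilon: substrate 0.79 M; coupling partner 3 M; run made earlier
- ochre: substrate 1.0 M; coupling partner 3.00 M; time 3.0 min
- grey: substrate 0.30 M; coupling partner 3.00 M; time 5.0 min

- zeta (time / s: product / %): 10.0: 0.9; 15.0: 0.9; 25.0: 1.2; 50.0: 6.2; 90.0: 12.6
- delta (time / s: product / %): 10.0: 0; 25.0: 1.8; 40.0: 3.8; 60.0: 7.3; 90.0: 11.5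
- epsilon (time / s: product / %): 20.0: 0.9; 40.0: 4.7; 50.0: 6.1; 80.0: 10.5; 90.0: 11.8

(scatter of a reading: 0.5 percentage points)

* which one finishes higher in amount of product, in percent of the substrate charged ("neither" within 2 percentage points) (ochre / grey / neither)
* amount of product at the end, in percent of the substrate charged, ochre
* amount of product at the end, in percent of the substrate charged, grey

- the analysis behind the earlier runs scatters by 0.5 percentage points, standard deviation

Take the settings in turn. By hand, a rate proportional to [substrate] leaves the percent curve where it is, while a rate blind to [substrate] lowers it as the charge grows; in the runs [substrate] goes from 0.32 M to 0.79 M and the readings at 90.0 s stay within 1.1 percentage points of one another, against a scatter of 0.5 points, so I read percent as independent of the charge and carry that up to ochre's 1.0 M, somewhat above the runs. Time, by hand, multiplies a rate, and the zeta and epsilon readings between 50.0 s and 90.0 s give the conversion clock, the share of the charge turned into product per second once the start-up is over, as 0.00151 s⁻¹. Drawn back, that line reaches zero at a lag (induction period) of 9.34 s. The first answer, clock times time after the lag, is 25.8% for ochre and 44.0% for grey. That keeps the rate unchanged, so I go round once more, letting the rate follow what has not yet become product, of which on average 0.5 of the first answer is gone, and my reckoning becomes 22.5% for ochre and 34.3% for grey, with grey the higher.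

The forecast names grey, with ochre at 24.5% (from 20% to 28%) and grey at 38% (from 30% to 44%), on the ground that “Time matters, not concentration, so grey finishes higher”. My grey stands lower than its figure.

The flasks give 22.1% in ochre and 32.7% in grey, so grey finishes higher, and the forecast's grey is 5.3 points too high, being about what first order to completion through the last zeta reading gives.

    second catalyst + open intermediate ⇌ catalyst intermediate (K = 2.00 M⁻¹, k = 0.570 M⁻¹ s⁻¹)
    substrate + free catalyst ⇌ free catalyst + open intermediate (K = 0.410, k = 0.370 M⁻¹ s⁻¹)
    free catalyst ⇌ dormant form (K = 29.0, k = 0.0180 s⁻¹)
    coupling partner + catalyst intermediate → second catalyst + product (k = 0.0540 M⁻¹ s⁻¹)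

Grey's longer time is part of its lead: stopped at ochre's time, grey stands at 24.1%. Its extra 2.00 min would be worth 18 points on the undiminished clock and bring 8.6 points, about half, and the curve in grey is held down in part by the way back from free catalyst + open intermediate to substrate + free catalyst together with the time given: without that way back grey reaches 48.5%, and left until 50.0 min it reaches 77.9%. For flask ochre stopped at 50 s, the clock gives 6.15% and, on the second round, 5.96%; that flask holds 5.48%.

The numbers in the tables are calculated for an exercise.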